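The pyran ring fused to ring A (the acyl-side benzene ring) is cut at its two arene bonds, O1–C8a and C4–C4a (chromene numbering). These sit on adjacent ring-A carbons, with C4a next to C5, the carbon that carries the diaryl-ether oxygen: a latent, polarised aryne. In the key step a 3-fluoroaryne, released from an ortho-silylaryl triflate, takes up 3-methylbut-2-enal by formal [2+2] addition, oxete opening and oxa-6π closure, giving the 2,2-dimethyl-2H-chromene in one operation. The C5 fluorine steers oxygen to C8a and carbon to C4a, later directs formylation and finally leaves in an SNAr reaction with the ring-B chromenol; oxidation, deprotection and lactonisation close the depsidone.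

Key step: step 3

Remark on the chemistry: the target has no stereocentre and no stereodefined acyclic double bond, so no step has to control configuration; the transient oxete and hemiaminal centres are racemic and are destroyed in the same flask.

Step 1
Reactants: 1 5-fluorobenzene-1,3-diol
Product: 5 3-fluoro-5-hydroxy-2-(trimethylsilyl)phenyl trifluoromethanesulfonate, via bis-silyl ether 2 (not isolated), via lithium phenolate 3 (not isolated), via silyl ether triflate 4 (not isolated)
Conditions: (Me3Si)2NH, 80 °C, then evaporation; LiN(iPr)2 (1.1 equiv), THF, −78 °C to rt; PhNTf2, −78 °C to rt; aq NH4Cl; citric acid, MeOH, rt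
Reagents that add atoms: hexamethyldisilazane C[Si](C)(C)N[Si](C)(C)C; N-phenylbis(trifluoromethanesulfonimide) O=S(=O)(N(c1ccccc1)S(=O)(=O)C(F)(F)F)C(F)(F)F
Why: Fluorine makes the two equivalent C–H bonds between F and OSiMe3 the most acidic, so the amide base metalates there and a 1,3 O-to-C silyl shift (retro-Brook rearrangement) gives phenolate 3, the only oxygen that is then triflated; this installs the C–Si/C–OTf pair and tells the two oxygens of the symmetric diol apart before mild methanolysis of the remaining O–Si bond.

Step 2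
Reactants: 5 3-fluoro-5-hydroxy-2-(trimethylsilyl)phenyl trifluoromethanesulfonate
Product: 6 3-fluoro-5-(methoxymethoxy)-2-(trimethylsilyl)phenyl trifluoromethanesulfonate
Conditions: MOMCl, iPr2NEt, CH2Cl2, 0 °C to rt
Reagents that add atoms: chloromethyl methyl ether COCCl
Why: O-Alkylation of the phenol (MOM protection) masks the acidic O–H, which would otherwise add to the aryne, with a group that later directs metalation and leaves under mild acid.

Step 3
Reactants: 6 3-fluoro-5-(methoxymethoxy)-2-(trimethylsilyl)phenyl trifluoromethanesulfonate; 7 3-methylbut-2-enal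
Product: 11 5-fluoro-7-(methoxymethoxy)-2,2-dimethyl-2H-chromene, via aryne 8 (not isolated), via benzoxete 9 (not isolated), via o-quinone methide 10 (not isolated)
Conditions: CsF (3 equiv), 7 (5 equiv), MeCN, rt, slow addition of 6
Reagents that add atoms: none
Why: Fluoride attacks silicon of 6 and expels triflate to give aryne 8; the carbonyl oxygen of the enal adds to the aryne carbon remote from fluorine, the aryl anion formed next to fluorine closes on the oxocarbenium carbon to give benzoxete 9, which opens by 4π-electrocyclic ring opening to o-quinone methide 10 and recloses by thermal oxa-6π-electrocyclisation onto the dimethyl-substituted alkene terminus, so that the pyran oxygen is the former aldehyde oxygen. The closest known reaction types are the insertion of arynes into the C=O bond of aldehydes and formamides and the annulation of arynes with α,β-unsaturated aldehydes to 2H-chromenes. The transient four-membered oxete closes by a stepwise polar [2+2] addition, and the six-membered pyran ring of the product closes by disrotatory 6π-electrocyclisation. No stereocentre remains, because the oxete carbon of 9 is racemic and becomes sp2 in 10. The step needs regioselectivity (oxygen to C8a, carbon to C4a), which the fluorine at C5 should secure through the known distortion of 3-haloarynes, the more distant OMOM group having only a weak opposing effect. It also needs the enal to outcompete a second aryne, which the excess of 7 and the slow release of 8 should secure, while the geometry of 10 is not critical because o-quinone methides isomerise readily.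

Step 4
Reactants: 11 5-fluoro-7-(methoxymethoxy)-2,2-dimethyl-2H-chromene
Product: 13 5-fluoro-7-(methoxymethoxy)-2,2-dimethyl-2H-chromene-6-carbaldehyde, via aryllithium 12 (not isolated)
Conditions: LiN(iPr)2, THF, −78 °C; DMF, −78 to 0 °C; aq NH4Cl
Reagents that add atoms: N,N-dimethylformamide CN(C)C=O
Why: Directed ortho-metalation: the C6–H flanked by fluorine and OMOM is the most acidic ring proton, the amide base removes it at −78 °C without adding to the styrene-type double bond and without loss of LiF from 12, and DMF formylates the carbanion.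

Step 5
Reactants: 13 5-fluoro-7-(methoxymethoxy)-2,2-dimethyl-2H-chromene-6-carbaldehyde; 14 1-bromo-3-methylbut-2-ene
Product: 17 5-fluoro-7-(methoxymethoxy)-2,2-dimethyl-8-(3-methylbut-2-en-1-yl)-2H-chromene-6-carbaldehyde, via amino alkoxide 15 (not isolated), via aryllithium 16 (not isolated)
Conditions: lithium 4-methylpiperazin-1-ide (from 1-methylpiperazine, n-BuLi), THF, −78 to −20 °C; s-BuLi, TMEDA, −78 to −40 °C; CuBr·SMe2, then 14, −78 °C to rt; aq NH4Cl
Reagents that add atoms: none
Why: Addition of the lithium amide masks the aldehyde in situ as α-amino alkoxide 15, the OMOM group then directs ortho-lithiation to the only remaining ring C–H (C8), and the aryl copper species formed with CuBr·SMe2 is allylated by prenyl bromide at its primary carbon (SN2), the aldehyde returning on aqueous work-up.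

Step 6
Reactants: 18 2,5-dibromobenzene-1,4-diol
Product: 19 1,4-dibromo-2,5-bis(methoxymethoxy)benzene
Conditions: MOMCl, iPr2NEt, CH2Cl2, 0 °C to rt
Reagents that add atoms: chloromethyl methyl ether COCCl
Why: Double O-alkylation (MOM protection) gives acetal ethers that survive organolithium, hot base and oxidant and leave together with the ring-A MOM group at the end.

Step 7
Reactants: 19 1,4-dibromo-2,5-bis(methoxymethoxy)benzene
Product: 22 2,5-bis(methoxymethoxy)benzene-1,4-diol, via dilithio arene 20 (not isolated), via bis-boronate 21 (not isolated)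
Conditions: n-BuLi (2.5 equiv), THF, −78 °C; B(OMe)3, −78 °C to rt; H2O2, aq NaOH, 0 °C; Na2S2O4 work-up
Reagents that add atoms: hydrogen peroxide OO
Why: Double bromine–lithium exchange at the pre-set positions gives 20, which is trapped as 21 and oxidised by alkaline peroxide (boronate 1,2-aryl shift) to the hydroquinone, the reductive work-up returning any quinone formed by over-oxidation.

Step 8
Reactants: 22 2,5-bis(methoxymethoxy)benzene-1,4-diol; 23 3-chloro-3-methylbut-1-yne
Product: 24 2,5-bis(methoxymethoxy)-4-[(2-methylbut-3-yn-2-yl)oxy]phenol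
Conditions: 22 (2.5 equiv), DBU, CuCl2·2H2O (0.1 mol %), MeCN, 0 °C, argon
Reagents that add atoms: none
Why: Copper-catalysed propargylic substitution of the tertiary chloride O-alkylates one phenol, and with the symmetric diol in excess monoalkylation should dominate while unreacted 22 is recovered.

Step 9
Reactants: 24 2,5-bis(methoxymethoxy)-4-[(2-methylbut-3-yn-2-yl)oxy]phenol
Product: 26 5,8-bis(methoxymethoxy)-2,2-dimethyl-2H-chromen-6-ol, via allenylphenol 25 (not isolated)
Conditions: xylenes, 140 °C, argon
Reagents that add atoms: none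
Why: Aromatic propargyl Claisen rearrangement to the only free ortho carbon gives 25, which by 1,5-hydrogen shift and oxa-6π-electrocyclisation closes the 2,2-dimethyl-2H-pyran ring and leaves the para hydroxyl free.

Step 10
Reactants: 17 5-fluoro-7-(methoxymethoxy)-2,2-dimethyl-8-(3-methylbut-2-en-1-yl)-2H-chromene-6-carbaldehyde; 26 5,8-bis(methoxymethoxy)-2,2-dimethyl-2H-chromen-6-ol
Product: 27 5-{[5,8-bis(methoxymethoxy)-2,2-dimethyl-2H-chromen-6-yl]oxy}-7-(methoxymethoxy)-2,2-dimethyl-8-(3-methylbut-2-en-1-yl)-2H-chromene-6-carbaldehyde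
Conditions: Cs2CO3, DMF, 80 °C
Reagents that add atoms: none
Why: Nucleophilic aromatic substitution by addition–elimination: the ortho formyl group stabilises the Meisenheimer intermediate, fluoride is the best leaving group for this mechanism and both ring oxygens are meta to the reacting carbon, so the phenoxide of 26 should displace fluoride and fix the ether bridge between C5 of the ring-A chromene and C6 of the ring-B chromene.

Step 11
Reactants: 27 the diaryl ether aldehyde
Product: 28 5-{[5,8-bis(methoxymethoxy)-2,2-dimethyl-2H-chromen-6-yl]oxy}-7-(methoxymethoxy)-2,2-dimethyl-8-(3-methylbut-2-en-1-yl)-2H-chromene-6-carboxylic acid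
Conditions: NaClO2, NaH2PO4, 2-methylbut-2-ene (excess), t-BuOH/THF/H2O, 0 °C to rt
Reagents that add atoms: sodium chlorite [Na+].[O-]Cl=O
Why: Pinnick oxidation converts the hindered aryl aldehyde into the acid chemoselectively, the alkene scavenger removing hypochlorous acid before it can attack the chromene and prenyl double bonds or the electron-rich rings.

Step 12
Reactants: 28 the tris-MOM carboxylic acid
Product: 29 5-[(5,8-dihydroxy-2,2-dimethyl-2H-chromen-6-yl)oxy]-7-hydroxy-2,2-dimethyl-8-(3-methylbut-2-en-1-yl)-2H-chromene-6-carboxylic acid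
Conditions: HCl (3 M in MeOH), THF, 40 °C, argon
Reagents that add atoms: none
Why: Acid-catalysed acetal exchange with methanol removes the three MOM groups under conditions mild enough to spare the prenyl and chromene alkenes, and argon protects the hydroquinone unit that is set free.

Step 13
Reactants: 29 the trihydroxy acid
Product: 30 Garcinisidone D
Conditions: DCC, DMAP (cat.), THF (1 mM), rt, argon
Reagents that add atoms: none
Why: Steglich-type lactonisation through the O-acylisourea: only the 5-OH of the ring-B unit, ortho to the ether bridge, can reach the carboxyl group (seven-membered ring), the 8-OH is para to the bridge and the ring-A 7-OH is held in a hydrogen bond to the carbonyl, while high dilution suppresses intermolecular acylation.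

Compound list
1 | 5-fluorobenzene-1,3-diol (5-fluororesorcinol) | Oc1cc(O)cc(F)c1 | starting material
2 | 1-fluoro-3,5-bis(trimethylsilyloxy)benzene | C[Si](C)(C)Oc1cc(F)cc(O[Si](C)(C)C)c1 | intermediate
3 | lithium 3-fluoro-2-(trimethylsilyl)-5-(trimethylsilyloxy)phenolate | [Li+].[O-]c1cc(O[Si](C)(C)C)cc(F)c1[Si](C)(C)C | intermediate
4 | 3-fluoro-2-(trimethylsilyl)-5-(trimethylsilyloxy)phenyl trifluoromethanesulfonate | C[Si](C)(C)Oc1cc(F)c([Si](C)(C)C)c(OS(=O)(=O)C(F)(F)F)c1 | intermediate
5 | 3-fluoro-5-hydroxy-2-(trimethylsilyl)phenyl trifluoromethanesulfonate | Oc1cc(F)c([Si](C)(C)C)c(OS(=O)(=O)C(F)(F)F)c1 | intermediate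
6 | 3-fluoro-5-(methoxymethoxy)-2-(trimethylsilyl)phenyl trifluoromethanesulfonate | COCOc1cc(F)c([Si](C)(C)C)c(OS(=O)(=O)C(F)(F)F)c1 | intermediate
7 | 3-methylbut-2-enal | CC(C)=CC=O | starting material
8 | 3-fluoro-5-(methoxymethoxy)benzyne | COCOC1=CC#CC(F)=C1 | intermediate
9 | 3-fluoro-5-(methoxymethoxy)-2-(2-methylprop-1-en-1-yl)-2H-benzo[b]oxete (racemic) | COCOc1cc(F)c2c(c1)OC2C=C(C)C | intermediate
10 | (6E)-5-fluoro-3-(methoxymethoxy)-6-(3-methylbut-2-en-1-ylidene)cyclohexa-2,4-dien-1-one | COCOC1=CC(=O)/C(=C\C=C(C)C)C(F)=C1 | intermediate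
11 | 5-fluoro-7-(methoxymethoxy)-2,2-dimethyl-2H-chromene | COCOc1cc(F)c2c(c1)OC(C)(C)C=C2 | intermediate
12 | [5-fluoro-7-(methoxymethoxy)-2,2-dimethyl-2H-chromen-6-yl]lithium | COCOc1cc2OC(C)(C)C=Cc2c(F)c1[Li] | intermediate
13 | 5-fluoro-7-(methoxymethoxy)-2,2-dimethyl-2H-chromene-6-carbaldehyde | COCOc1cc2OC(C)(C)C=Cc2c(F)c1C=O | intermediate
14 | 1-bromo-3-methylbut-2-ene (prenyl bromide) | CC(C)=CCBr | starting material
15 | lithium [5-fluoro-7-(methoxymethoxy)-2,2-dimethyl-2H-chromen-6-yl](4-methylpiperazin-1-yl)methanolate (racemic) | COCOc1cc2OC(C)(C)C=Cc2c(F)c1C([O-])N1CCN(C)CC1.[Li+] | intermediate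
16 | 8-lithio derivative of 15 (racemic) | COCOc1c([Li])c2OC(C)(C)C=Cc2c(F)c1C([O-])N1CCN(C)CC1.[Li+] | intermediate
17 | 5-fluoro-7-(methoxymethoxy)-2,2-dimethyl-8-(3-methylbut-2-en-1-yl)-2H-chromene-6-carbaldehyde | COCOc1c(CC=C(C)C)c2OC(C)(C)C=Cc2c(F)c1C=O | intermediate
18 | 2,5-dibromobenzene-1,4-diol | Oc1cc(Br)c(O)cc1Br | starting material
19 | 1,4-dibromo-2,5-bis(methoxymethoxy)benzene | COCOc1cc(Br)c(OCOC)cc1Br | intermediate
20 | [2,5-bis(methoxymethoxy)-1,4-phenylene]dilithium | COCOc1cc([Li])c(OCOC)cc1[Li] | intermediate
21 | tetramethyl [2,5-bis(methoxymethoxy)-1,4-phenylene]diboronate | COCOc1cc(B(OC)OC)c(OCOC)cc1B(OC)OC | intermediate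
22 | 2,5-bis(methoxymethoxy)benzene-1,4-diol | COCOc1cc(O)c(OCOC)cc1O | intermediate
23 | 3-chloro-3-methylbut-1-yne | CC(C)(Cl)C#C | starting material
24 | 2,5-bis(methoxymethoxy)-4-[(2-methylbut-3-yn-2-yl)oxy]phenol | COCOc1cc(OC(C)(C)C#C)c(OCOC)cc1O | intermediate
25 | 2,5-bis(methoxymethoxy)-3-(3-methylbuta-1,2-dien-1-yl)benzene-1,4-diol | Oc1cc(OCOC)c(O)c(C=C=C(C)C)c1OCOC | intermediate
26 | 5,8-bis(methoxymethoxy)-2,2-dimethyl-2H-chromen-6-ol | Oc1cc(OCOC)c2c(c1OCOC)C=CC(C)(C)O2 | intermediate
27 | 5-{[5,8-bis(methoxymethoxy)-2,2-dimethyl-2H-chromen-6-yl]oxy}-7-(methoxymethoxy)-2,2-dimethyl-8-(3-methylbut-2-en-1-yl)-2H-chromene-6-carbaldehyde | COCOc1c(CC=C(C)C)c2OC(C)(C)C=Cc2c(Oc2cc(OCOC)c3OC(C)(C)C=Cc3c2OCOC)c1C=O | intermediate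
28 | 5-{[5,8-bis(methoxymethoxy)-2,2-dimethyl-2H-chromen-6-yl]oxy}-7-(methoxymethoxy)-2,2-dimethyl-8-(3-methylbut-2-en-1-yl)-2H-chromene-6-carboxylic acid | COCOc1c(CC=C(C)C)c2OC(C)(C)C=Cc2c(Oc2cc(OCOC)c3OC(C)(C)C=Cc3c2OCOC)c1C(=O)O | intermediate
29 | 5-[(5,8-dihydroxy-2,2-dimethyl-2H-chromen-6-yl)oxy]-7-hydroxy-2,2-dimethyl-8-(3-methylbut-2-en-1-yl)-2H-chromene-6-carboxylic acid | Oc1c(CC=C(C)C)c2OC(C)(C)C=Cc2c(Oc2cc(O)c3OC(C)(C)C=Cc3c2O)c1C(=O)O | intermediate
30 | Garcinisidone D | CC(C)=CCc1c(O)c2c(c3c1OC(C)(C)C=C3)Oc1cc(O)c3c(c1OC2=O)C=CC(C)(C)O3 | target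

Total step count: 13. Longest linear sequence: 9 steps (steps 1 to 5, then 10 to 13); the ring-B branch (steps 6 to 9) joins at step 10.

The three steps most likely to fail

Step 5 (in situ protection, metalation, prenylation). The aldehyde may be masked incompletely, so that s-BuLi adds to the carbonyl group, or the alkyllithium may add across the styrene-type C3=C4 bond before it removes the C8 proton. The fallback sets out from aldehyde 13 and avoids organolithium chemistry: electrophilic iodination with N-iodosuccinimide and catalytic CF3CO2H in MeCN at 0 °C should place iodine at C8, the only free ring position and ortho to two oxygens, to give 5-fluoro-8-iodo-7-(methoxymethoxy)-2,2-dimethyl-2H-chromene-6-carbaldehyde F4. A Stille coupling of the iodide with tributyl(3-methylbut-2-en-1-yl)stannane (Pd(PPh3)4, LiCl, DMF, 90 °C) should then deliver the prenyl group at its primary carbon and come back to the route at compound 17.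

Step 10 (SNAr ether formation). Addition–elimination may be slow at a fluoroarene that is substituted at both ortho positions and whose formyl group is weakened by two oxygen donors, and material may be lost to base over long heating. The fallback sets out from 17 and replaces the hindered SNAr by a palladium-catalysed coupling: the small alkoxide of 2-(methylsulfonyl)ethanol (NaH, DMF, 0 °C to rt) should displace fluoride to give 7-(methoxymethoxy)-2,2-dimethyl-8-(3-methylbut-2-en-1-yl)-5-[2-(methylsulfonyl)ethoxy]-2H-chromene-6-carbaldehyde F5. This ether loses methyl vinyl sulfone in the same flask to give 5-hydroxy-7-(methoxymethoxy)-2,2-dimethyl-8-(3-methylbut-2-en-1-yl)-2H-chromene-6-carbaldehyde F6, and Tf2O with pyridine converts the phenol into 6-formyl-7-(methoxymethoxy)-2,2-dimethyl-8-(3-methylbut-2-en-1-yl)-2H-chromen-5-yl trifluoromethanesulfonate F7. A Buchwald–Hartwig etherification of the triflate with chromenol 26 (Pd(OAc)2, t-BuXPhos, K3PO4, toluene, 100 °C) should give diaryl ether 27, where the route is rejoined.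

Step 3 (key step). The aryne may partition away from the wanted path: addition of fluoride or acetonitrile, capture of the o-quinone methide by a second aryne, or enolisation of the enal by fluoride would each lower the flux through the electrocyclisation. The fallback sets out from 6 and divides the annulation into known stages: aryne generation with CsF in DMF as solvent should give insertion into the formamide C=O bond, with the same orientation (oxygen remote from fluorine), to give 3-fluoro-5-(methoxymethoxy)-N,N-dimethyl-2H-benzo[b]oxet-2-amine F1. This is hydrolysed on work-up to 2-fluoro-6-hydroxy-4-(methoxymethoxy)benzaldehyde F2, and 2-methylprop-1-enylmagnesium bromide (2.2 equiv, THF, 0 °C) adds to give 3-fluoro-2-(1-hydroxy-3-methylbut-2-en-1-yl)-5-(methoxymethoxy)phenol F3. Heating this allylic alcohol in toluene at 110 °C should dehydrate it to o-quinone methide 10, which closes to chromene 11, where the route is rejoined.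

Further compounds
F1 | step 3 | 3-fluoro-5-(methoxymethoxy)-N,N-dimethyl-2H-benzo[b]oxet-2-amine (racemic) | COCOc1cc(F)c2c(c1)OC2N(C)C
F2 | step 3 | 2-fluoro-6-hydroxy-4-(methoxymethoxy)benzaldehyde | COCOc1cc(O)c(C=O)c(F)c1
F3 | step 3 | 3-fluoro-2-(1-hydroxy-3-methylbut-2-en-1-yl)-5-(methoxymethoxy)phenol (racemic) | COCOc1cc(O)c(C(O)C=C(C)C)c(F)c1
F4 | step 5 | 5-fluoro-8-iodo-7-(methoxymethoxy)-2,2-dimethyl-2H-chromene-6-carbaldehyde | COCOc1c(I)c2OC(C)(C)C=Cc2c(F)c1C=O
F5 | step 10 | 7-(methoxymethoxy)-2,2-dimethyl-8-(3-methylbut-2-en-1-yl)-5-[2-(methylsulfonyl)ethoxy]-2H-chromene-6-carbaldehyde | COCOc1c(CC=C(C)C)c2OC(C)(C)C=Cc2c(OCCS(C)(=O)=O)c1C=O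
F6 | step 10 | 5-hydroxy-7-(methoxymethoxy)-2,2-dimethyl-8-(3-methylbut-2-en-1-yl)-2H-chromene-6-carbaldehyde | COCOc1c(CC=C(C)C)c2OC(C)(C)C=Cc2c(O)c1C=O
F7 | step 10 | 6-formyl-7-(methoxymethoxy)-2,2-dimethyl-8-(3-methylbut-2-en-1-yl)-2H-chromen-5-yl trifluoromethanesulfonate | COCOc1c(CC=C(C)C)c2OC(C)(C)C=Cc2c(OS(=O)(=O)C(F)(F)F)c1C=O
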